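**Retrosynthetic overview**

Numbering: C1 (CH–aryl), C2 (CH–C9), C3 (=C–C10), C4 (=CH), fusion carbons C4a and C8a (C8a on C1), ring A C5–C8, with C9 on C2 and C10 on C3.
1. The route rests on two features: C1 carries a 4-hydroxy-3,5-dimethoxyphenyl ring, so C1 can be the exocyclic carbon of a para-quinone methide, and C2 is α to C9, which can be held as an aldehyde.
2. Target 26 ⇐ lactone 24 (temporary C9–O–C10 tie, so that C9 is reduced and C10 finishes as the aldehyde) ⇐ formyl ester 21.
3. 21 ⇐ carbinol aldehyde 17 by the C1–C2 bond: enamine carbon C2 closes onto quinone methide carbon C1. Ring B is the only carbocycle built; ring A and the pendant ring both come from syringaldehyde 1.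
4. 17 ⇐ ring A aldehyde 9 by Horner–Wadsworth–Emmons olefination (C3=C4) with allyl phosphonate 12, then cleavage of the allyl terminus to C9H=O.
5. 9 ⇐ C8a–C1 bond by addition of the aryllithium from bromo acetal 4 to O-silylsyringaldehyde 5.

Key step: step 11

Remark: the target is taken as the open hydroxy-enal drawn (its lactol tautomer 25 is expected to be the minor form), and the sense of induction in step 11 is assigned by analogy, so the antipodal catalyst would be used if the opposite sense were found.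

**Route**

Step 1
Reactants: 1 syringaldehyde
Product: 2 4-(benzyloxy)-3,5-dimethoxybenzaldehyde
Conditions: BnBr, K2CO3, DMF, 60 °C
Reagents that add atoms: benzyl bromide, BrCc1ccccc1
Why: Williamson O-alkylation of the phenoxide; the benzyl ether should survive n-BuLi, base, fluoride and hydride and is taken off at the lactone stage.

Step 2
Reactants: 2 4-(benzyloxy)-3,5-dimethoxybenzaldehyde
Product: 3 4-(benzyloxy)-2-bromo-3,5-dimethoxybenzaldehyde
Conditions: NBS, MeCN, rt → 50 °C, dark
Reagents that add atoms: N-bromosuccinimide, O=C1CCC(=O)N1Br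
Why: electrophilic aromatic bromination at the only open position (the two are equivalent), which is ortho and para to the methoxy groups, as is usual for 3,4,5-trialkoxybenzaldehydes.

Step 3
Reactants: 3 4-(benzyloxy)-2-bromo-3,5-dimethoxybenzaldehyde
Product: 4 2-(benzyloxy)-4-bromo-5-(dimethoxymethyl)-1,3-dimethoxybenzene
Conditions: HC(OMe)3, MeOH, TsOH·H2O (cat.), 50 °C; then Et3N
Reagents that add atoms: trimethyl orthoformate, COC(OC)OC; methanol, CO
Why: acid-catalysed acetalisation driven by the orthoester masks the aldehyde for the halogen–lithium exchange, and the dimethyl acetal of an electron-rich benzaldehyde is later released by very mild acid.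

Step 4
Reactants: 1 syringaldehyde
Product: 5 4-[(tert-butyldimethylsilyl)oxy]-3,5-dimethoxybenzaldehyde
Conditions: TBSCl, imidazole, DMF, rt
Reagents that add atoms: tert-butyldimethylsilyl chloride, CC(C)(C)[Si](C)(C)Cl
Why: imidazole-promoted O-silylation of the phenol; the aryl silyl ether should tolerate the aryllithium at −78 °C and is cleaved by fluoride in step 10.

Step 5
Reactants: 4 2-(benzyloxy)-4-bromo-5-(dimethoxymethyl)-1,3-dimethoxybenzene; 5 4-[(tert-butyldimethylsilyl)oxy]-3,5-dimethoxybenzaldehyde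
Product: 8 racemic diarylmethyl triethylsilyl ether [3-(benzyloxy)-6-(dimethoxymethyl)-2,4-dimethoxyphenyl]{4-[(tert-butyldimethylsilyl)oxy]-3,5-dimethoxyphenyl}methoxy(triethyl)silane, via aryllithium 6 (not isolated), via lithium alkoxide 7 (not isolated)
Conditions: n-BuLi, THF, −78 °C; then 5, −78 °C; then Et3SiCl, DMAP (cat.), −78 °C → rt
Reagents that add atoms: chlorotriethylsilane, CC[Si](Cl)(CC)CC
Why: bromine–lithium exchange outpaces attack on the acetal or benzyl ether at −78 °C, the aryllithium adds 1,2 to the aldehyde (the racemic carbinol centre is of no consequence because C1 becomes planar in step 11), and O-silylation in the same flask keeps the carbinol from later closing onto the aldehyde (lactol) or onto C4 of the acrylate (oxa-Michael).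

Step 6
Reactants: 8 racemic diarylmethyl triethylsilyl ether acetal
Product: 9 racemic 4-(benzyloxy)-2-[{4-[(tert-butyldimethylsilyl)oxy]-3,5-dimethoxyphenyl}(triethylsilyloxy)methyl]-3,5-dimethoxybenzaldehyde
Conditions: PPTS (cat.), acetone/H2O (10:1), rt
Reagents that add atoms: water, O
Why: acetal hydrolysis under pyridinium catalysis; the para-benzyloxy group makes the oxocarbenium ion easy to form, so the acetal should go well before either silyl ether is touched.

Step 7
Reactants: 10 trimethyl phosphonoacetate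
Product: 12 racemic methyl 2-(dimethoxyphosphoryl)pent-4-enoate, via sodium phosphonate 11 (not isolated)
Conditions: NaH, THF, 0 °C; then allyl bromide, 0 °C → rt
Reagents that add atoms: allyl bromide, C=CCBr
Why: SN2 C-alkylation of the stabilised phosphonate carbanion with an allylic halide; a slight excess of 10 limits dialkylation.

Step 8
Reactants: 9 racemic ring A aldehyde; 12 racemic methyl 2-(dimethoxyphosphoryl)pent-4-enoate
Product: 14 racemic methyl (2E)-2-{[4-(benzyloxy)-2-[{4-[(tert-butyldimethylsilyl)oxy]-3,5-dimethoxyphenyl}(triethylsilyloxy)methyl]-3,5-dimethoxyphenyl]methylidene}pent-4-enoate, via sodium phosphonate 13 (not isolated)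
Conditions: NaH, THF, 0 °C; then 9, 0 → 40 °C
Reagents that add atoms: none
Why: Horner–Wadsworth–Emmons olefination; α-substituted phosphonoacetates should give with aryl aldehydes mainly the (E)-acrylate, in which the aryl group is cis to the CH2 arm (C2) as ring closure requires, and the minor (Z)-isomer is removed by chromatography.

Step 9
Reactants: 14 racemic methyl (2E)-2-(arylmethylidene)pent-4-enoate
Product: 16 racemic methyl (2E)-3-{4-(benzyloxy)-2-[{4-[(tert-butyldimethylsilyl)oxy]-3,5-dimethoxyphenyl}(triethylsilyloxy)methyl]-3,5-dimethoxyphenyl}-2-(2-oxoethyl)prop-2-enoate, via diol 15 (not isolated)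
Conditions: OsO4 (2 mol%), NaIO4, 2,6-lutidine, dioxane/H2O (3:1), rt
Reagents that add atoms: osmium tetroxide, O=[Os](=O)(=O)=O (catalytic); sodium periodate, [Na+].[O-]I(=O)(=O)=O (terminal oxygen source)
Why: Lemieux–Johnson cleavage, in which OsO4 should dihydroxylate the unhindered monosubstituted alkene much faster than the trisubstituted, ester-conjugated and ortho-shielded C3=C4 bond, and NaIO4 cleaves the diol to the C9 aldehyde.

Step 10
Reactants: 16 racemic bis-silylated aldehyde
Product: 17 racemic methyl (2E)-3-{4-(benzyloxy)-2-[hydroxy(4-hydroxy-3,5-dimethoxyphenyl)methyl]-3,5-dimethoxyphenyl}-2-(2-oxoethyl)prop-2-enoate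
Conditions: Bu4NF, AcOH (1:1), THF, 0 °C
Reagents that add atoms: none
Why: fluoride-mediated desilylation of the aryl and the secondary silyl ether, with acetic acid buffering so that neither phenoxide nor aldehyde enolate builds up and the free 4-hydroxybenzhydrol should survive; 17 is used at once.

Step 11
Reactants: 17 racemic carbinol aldehyde
Product: 21 methyl (1S,2R)-7-(benzyloxy)-2-formyl-1-(4-hydroxy-3,5-dimethoxyphenyl)-6,8-dimethoxy-1,2-dihydronaphthalene-3-carboxylate, via para-quinone methide 18 (not isolated), via dienamine 19 (not isolated), via cyclised iminium 20 (not isolated)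
Conditions: (R)-2-[diphenyl(trimethylsilyloxy)methyl]pyrrolidine (20 mol%), 4-O2NC6H4CO2H (40 mol%), CHCl3 (0.02 M), 0 °C → rt, under argon
Reagents that add atoms: none
Why: Proposed new method: the acid dehydrates the 4-hydroxybenzhydrol of 17 to para-quinone methide 18 while the amine condenses with C9 to give dienamine 19, whose C2 adds to the exocyclic C1 in a 1,6-addition that rearomatises the pendant ring, and hydrolysis of iminium 20 returns the catalyst. The closest known reactions are the diarylprolinol silyl ether-catalysed intermolecular 1,6-addition of aldehydes to para-quinone methides and the amine-catalysed SN1-type α-alkylation of aldehydes with benzhydrols, so only the intramolecular setting and the dienamine are untested. Ring B closes in a 6-(enolexo)-exo-trig mode, with the (E)-C3=C4 bond holding C2 within reach of C1. C2 is set by the catalyst: the CPh2(OSiMe3) arm of the (R)-pyrrolidine blocks one face of the s-trans (E)-enamine, so C1 should arrive on the open Re face and give 2R, by analogy with the sense of intermolecular enamine alkylations. C1 is set relative to C2 in the cyclic transition state, where the quinone methide ring should take the side of the forming ring away from the enamine arm, giving 1,2-trans and hence 1S. The step needs α- and not γ-attack of the dienamine (γ-attack would need a four-membered ring) and amine-bound, not enol, closure, which the weak substoichiometric acid and high dilution should secure; the trans ratio has to be kinetic, because later epimerisation of a cis isomer at C2 would lead to the antipode.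

Step 12
Reactants: 21 methyl (1S,2R)-2-formyl-1,2-dihydronaphthalene-3-carboxylate (crude, after a short silica plug)
Product: 23 (3aR,4S)-6-(benzyloxy)-4-(4-hydroxy-3,5-dimethoxyphenyl)-5,7-dimethoxy-3a,4-dihydronaphtho[2,3-c]furan-1(3H)-one, via hydroxy ester 22 (not isolated)
Conditions: NaBH4, THF/MeOH (4:1), −20 °C; then PPTS (cat.), CH2Cl2, rt
Reagents that add atoms: none
Why: chemoselective borohydride reduction of the aldehyde (ester and C3=C4 untouched) before C2 can epimerise, then acylation of the C9 hydroxyl by the neighbouring C10 ester to the five-membered lactone, with no change at C1 or C2.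

Step 13
Reactants: 23 benzyl-protected lactone
Product: 24 (3aR,4S)-6-hydroxy-4-(4-hydroxy-3,5-dimethoxyphenyl)-5,7-dimethoxy-3a,4-dihydronaphtho[2,3-c]furan-1(3H)-one
Conditions: BCl3, C6HMe5, CH2Cl2, −78 °C; then MeOH
Reagents that add atoms: none
Why: Lewis acid cleavage of the aryl benzyl ether at −78 °C with pentamethylbenzene as benzyl cation trap (Friedel–Crafts scavenging), conditions that should leave the methyl ethers, the lactone and C3=C4 alone.

Step 14
Reactants: 24 bis-phenol lactone
Product: 26 (3R,4S)-6-hydroxy-4-(4-hydroxy-3,5-dimethoxyphenyl)-3-(hydroxymethyl)-5,7-dimethoxy-3,4-dihydronaphthalene-2-carbaldehyde, via lactol 25 (not isolated)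
Conditions: i-Bu2AlH (4 equiv), THF/CH2Cl2, −78 °C; then aq. potassium sodium tartrate
Reagents that add atoms: none
Why: partial reduction of the lactone stops at the aluminium hemiacetal at −78 °C (two equivalents are used up by the phenols), and on work-up the lactol should open to the hydroxy-enal, which is favoured by conjugation of C10=O with C3=C4 and ring A.

**Compound list**

1 | syringaldehyde (4-hydroxy-3,5-dimethoxybenzaldehyde) | COc1cc(C=O)cc(OC)c1O | starting material
2 | 4-(benzyloxy)-3,5-dimethoxybenzaldehyde | COc1cc(C=O)cc(OC)c1OCc1ccccc1 | intermediate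
3 | 4-(benzyloxy)-2-bromo-3,5-dimethoxybenzaldehyde | COc1cc(C=O)c(Br)c(OC)c1OCc1ccccc1 | intermediate
4 | 2-(benzyloxy)-4-bromo-5-(dimethoxymethyl)-1,3-dimethoxybenzene | COC(OC)c1cc(OC)c(OCc2ccccc2)c(OC)c1Br | intermediate
5 | 4-[(tert-butyldimethylsilyl)oxy]-3,5-dimethoxybenzaldehyde | COc1cc(C=O)cc(OC)c1O[Si](C)(C)C(C)(C)C | intermediate
6 | [3-(benzyloxy)-6-(dimethoxymethyl)-2,4-dimethoxyphenyl]lithium | [Li]c1c(C(OC)OC)cc(OC)c(OCc2ccccc2)c1OC | intermediate (not isolated)
7 | lithium alkoxide of the diarylmethanol from 6 and 5 (racemic) | [Li+].[O-]C(c1cc(OC)c(O[Si](C)(C)C(C)(C)C)c(OC)c1)c1c(C(OC)OC)cc(OC)c(OCc2ccccc2)c1OC | intermediate (not isolated)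
8 | [3-(benzyloxy)-6-(dimethoxymethyl)-2,4-dimethoxyphenyl]{4-[(tert-butyldimethylsilyl)oxy]-3,5-dimethoxyphenyl}methoxy(triethyl)silane (racemic) | CC[Si](CC)(CC)OC(c1cc(OC)c(O[Si](C)(C)C(C)(C)C)c(OC)c1)c1c(C(OC)OC)cc(OC)c(OCc2ccccc2)c1OC | intermediate
9 | 4-(benzyloxy)-2-[{4-[(tert-butyldimethylsilyl)oxy]-3,5-dimethoxyphenyl}(triethylsilyloxy)methyl]-3,5-dimethoxybenzaldehyde (racemic) | CC[Si](CC)(CC)OC(c1cc(OC)c(O[Si](C)(C)C(C)(C)C)c(OC)c1)c1c(C=O)cc(OC)c(OCc2ccccc2)c1OC | intermediate
10 | trimethyl phosphonoacetate | COC(=O)CP(=O)(OC)OC | starting material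
11 | sodium salt of trimethyl phosphonoacetate | [Na+].COC(=O)[CH-]P(=O)(OC)OC | intermediate (not isolated)
12 | methyl 2-(dimethoxyphosphoryl)pent-4-enoate (racemic) | COC(=O)C(CC=C)P(=O)(OC)OC | intermediate
13 | sodium salt of 12 | [Na+].COC(=O)[C-](CC=C)P(=O)(OC)OC | intermediate (not isolated)
14 | methyl (2E)-2-{[4-(benzyloxy)-2-[{4-[(tert-butyldimethylsilyl)oxy]-3,5-dimethoxyphenyl}(triethylsilyloxy)methyl]-3,5-dimethoxyphenyl]methylidene}pent-4-enoate (racemic) | CC[Si](CC)(CC)OC(c1cc(OC)c(O[Si](C)(C)C(C)(C)C)c(OC)c1)c1c(/C=C(\CC=C)C(=O)OC)cc(OC)c(OCc2ccccc2)c1OC | intermediate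
15 | methyl (2E)-2-(arylmethylidene)-4,5-dihydroxypentanoate, aryl as in 14 (mixture of diastereomers) | CC[Si](CC)(CC)OC(c1cc(OC)c(O[Si](C)(C)C(C)(C)C)c(OC)c1)c1c(/C=C(\CC(O)CO)C(=O)OC)cc(OC)c(OCc2ccccc2)c1OC | intermediate (not isolated)
16 | methyl (2E)-3-{4-(benzyloxy)-2-[{4-[(tert-butyldimethylsilyl)oxy]-3,5-dimethoxyphenyl}(triethylsilyloxy)methyl]-3,5-dimethoxyphenyl}-2-(2-oxoethyl)prop-2-enoate (racemic) | CC[Si](CC)(CC)OC(c1cc(OC)c(O[Si](C)(C)C(C)(C)C)c(OC)c1)c1c(/C=C(\CC=O)C(=O)OC)cc(OC)c(OCc2ccccc2)c1OC | intermediate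
17 | methyl (2E)-3-{4-(benzyloxy)-2-[hydroxy(4-hydroxy-3,5-dimethoxyphenyl)methyl]-3,5-dimethoxyphenyl}-2-(2-oxoethyl)prop-2-enoate (racemic; key-step precursor) | COc1cc(C(O)c2c(/C=C(\CC=O)C(=O)OC)cc(OC)c(OCc3ccccc3)c2OC)cc(OC)c1O | intermediate
18 | para-quinone methide of 17 (exocyclic carbon C1) | COC1=CC(=Cc2c(/C=C(\CC=O)C(=O)OC)cc(OC)c(OCc3ccccc3)c2OC)C=C(OC)C1=O | intermediate (not isolated)
19 | (E)-dienamine of 18 with the (R)-pyrrolidine catalyst | COC1=CC(=Cc2c(/C=C(\C=C\N3CCC[C@@H]3C(c4ccccc4)(c4ccccc4)O[Si](C)(C)C)C(=O)OC)cc(OC)c(OCc4ccccc4)c2OC)C=C(OC)C1=O | intermediate (not isolated)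
20 | cyclised (1S,2R)-iminium phenoxide zwitterion | COc1cc([C@H]2c3c(cc(OC)c(OCc4ccccc4)c3OC)C=C(C(=O)OC)[C@@H]2C=[N+]5CCC[C@@H]5C(c6ccccc6)(c6ccccc6)O[Si](C)(C)C)cc(OC)c1[O-] | intermediate (not isolated)
21 | methyl (1S,2R)-7-(benzyloxy)-2-formyl-1-(4-hydroxy-3,5-dimethoxyphenyl)-6,8-dimethoxy-1,2-dihydronaphthalene-3-carboxylate (key-step product) | COc1cc([C@H]2c3c(cc(OC)c(OCc4ccccc4)c3OC)C=C(C(=O)OC)[C@@H]2C=O)cc(OC)c1O | intermediate
22 | methyl (1S,2R)-7-(benzyloxy)-1-(4-hydroxy-3,5-dimethoxyphenyl)-2-(hydroxymethyl)-6,8-dimethoxy-1,2-dihydronaphthalene-3-carboxylate | COc1cc([C@H]2c3c(cc(OC)c(OCc4ccccc4)c3OC)C=C(C(=O)OC)[C@@H]2CO)cc(OC)c1O | intermediate (not isolated)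
23 | (3aR,4S)-6-(benzyloxy)-4-(4-hydroxy-3,5-dimethoxyphenyl)-5,7-dimethoxy-3a,4-dihydronaphtho[2,3-c]furan-1(3H)-one | COc1cc([C@H]2c3c(cc(OC)c(OCc4ccccc4)c3OC)C=C5C(=O)OC[C@H]25)cc(OC)c1O | intermediate
24 | (3aR,4S)-6-hydroxy-4-(4-hydroxy-3,5-dimethoxyphenyl)-5,7-dimethoxy-3a,4-dihydronaphtho[2,3-c]furan-1(3H)-one | COc1cc([C@H]2c3c(cc(OC)c(O)c3OC)C=C5C(=O)OC[C@H]25)cc(OC)c1O | intermediate
25 | (3aR,4S)-4-(4-hydroxy-3,5-dimethoxyphenyl)-5,7-dimethoxy-1,3,3a,4-tetrahydronaphtho[2,3-c]furan-1,6-diol (lactol, both anomers) | COc1cc([C@H]2c3c(cc(OC)c(O)c3OC)C=C5C(O)OC[C@H]25)cc(OC)c1O | intermediate (not isolated)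
26 | (3R,4S)-6-hydroxy-4-(4-hydroxy-3,5-dimethoxyphenyl)-3-(hydroxymethyl)-5,7-dimethoxy-3,4-dihydronaphthalene-2-carbaldehyde | COc1cc([C@H]2c3c(cc(OC)c(O)c3OC)C=C(C=O)[C@@H]2CO)cc(OC)c1O | target

**Step count**

Total: 14 steps. Longest linear sequence: 12 steps (steps 1, 2, 3, 5, 6, 8, 9, 10, 11, 12, 13, 14).

**Steps most likely to fail**

1. Step 11. The closure may run with poor facial selectivity, or be overtaken by acid-catalysed closure through the enol (racemic), by oxa-Michael addition of the carbinol oxygen to C4, or by loss of trans selectivity. The fallback uses known chemistry, sets out from 1 and comes back at 24. Knoevenagel–Doebner condensation of 1 with malonic acid (pyridine, piperidine) should give sinapic acid F1. Its known oxidative dimerisation in aerated aqueous buffer (pH about 8.5) gives racemic trans-7-hydroxy-1-(4-hydroxy-3,5-dimethoxyphenyl)-6,8-dimethoxy-1,2-dihydronaphthalene-2,3-dicarboxylic acid F2, which already holds the whole skeleton. Fischer esterification (MeOH, H2SO4) should give the racemic dimethyl ester F3, and preparative HPLC on a chiral stationary phase the (1S,2R)-dimethyl ester F4. LiOH (THF/H2O, 0 °C) should hydrolyse the C9 ester first, because the C10 ester is deactivated by conjugation with the C7 phenoxide through C3=C4, giving the half-ester F5. BH3·SMe2 should reduce the acid to the hydroxy ester F6, which lactonises on acidic work-up to 24.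

2. Step 10. While fluoride frees the phenol, the carbinol may ionise early, so that closure occurs without the catalyst (racemic) or the material oligomerises. The fallback sets out from 16 and comes back at 18. KHF2 in MeOH at rt should cleave only the aryl silyl ether and give the phenol triethylsilyl ether F7, which is never handled as a free carbinol. F7 is put directly under the conditions of step 11, where the acid ionises the C1–OSiEt3 bond (loss of Et3SiOH) to the same para-quinone methide 18.

3. Step 14. The aluminium hemiacetal may collapse early and be reduced further to the diol, or the aluminium phenoxides may precipitate and stall the reduction. The fallback sets out from 24 and comes back at 26. Opening of the lactone with Me(MeO)NH·HCl and AlMe3 (CH2Cl2, 0 °C → rt) should give the hydroxy Weinreb amide F8. Its reduction with LiAlH4 (THF, −40 °C) stops at the chelated tetrahedral stage and releases 26 on hydrolysis, so over-reduction is excluded by design.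

**Further compounds**

F1 | step 11 | sinapic acid | COc1cc(/C=C/C(=O)O)cc(OC)c1O
F2 | step 11 | racemic trans-7-hydroxy-1-(4-hydroxy-3,5-dimethoxyphenyl)-6,8-dimethoxy-1,2-dihydronaphthalene-2,3-dicarboxylic acid | COc1cc([C@H]2c3c(cc(OC)c(O)c3OC)C=C(C(=O)O)[C@@H]2C(=O)O)cc(OC)c1O.COc1cc([C@@H]2c3c(cc(OC)c(O)c3OC)C=C(C(=O)O)[C@H]2C(=O)O)cc(OC)c1O
F3 | step 11 | racemic trans dimethyl ester of F2 | COc1cc([C@H]2c3c(cc(OC)c(O)c3OC)C=C(C(=O)OC)[C@@H]2C(=O)OC)cc(OC)c1O.COc1cc([C@@H]2c3c(cc(OC)c(O)c3OC)C=C(C(=O)OC)[C@H]2C(=O)OC)cc(OC)c1O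
F4 | step 11 | dimethyl (1S,2R)-7-hydroxy-1-(4-hydroxy-3,5-dimethoxyphenyl)-6,8-dimethoxy-1,2-dihydronaphthalene-2,3-dicarboxylate | COc1cc([C@H]2c3c(cc(OC)c(O)c3OC)C=C(C(=O)OC)[C@@H]2C(=O)OC)cc(OC)c1O
F5 | step 11 | (1S,2R)-7-hydroxy-1-(4-hydroxy-3,5-dimethoxyphenyl)-6,8-dimethoxy-3-(methoxycarbonyl)-1,2-dihydronaphthalene-2-carboxylic acid | COc1cc([C@H]2c3c(cc(OC)c(O)c3OC)C=C(C(=O)OC)[C@@H]2C(=O)O)cc(OC)c1O
F6 | step 11 | methyl (1S,2R)-7-hydroxy-1-(4-hydroxy-3,5-dimethoxyphenyl)-2-(hydroxymethyl)-6,8-dimethoxy-1,2-dihydronaphthalene-3-carboxylate | COc1cc([C@H]2c3c(cc(OC)c(O)c3OC)C=C(C(=O)OC)[C@@H]2CO)cc(OC)c1O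
F7 | step 10 | methyl (2E)-3-{4-(benzyloxy)-2-[(4-hydroxy-3,5-dimethoxyphenyl)(triethylsilyloxy)methyl]-3,5-dimethoxyphenyl}-2-(2-oxoethyl)prop-2-enoate (racemic) | CC[Si](CC)(CC)OC(c1cc(OC)c(O)c(OC)c1)c1c(/C=C(\CC=O)C(=O)OC)cc(OC)c(OCc2ccccc2)c1OC
F8 | step 14 | (1S,2R)-7-hydroxy-1-(4-hydroxy-3,5-dimethoxyphenyl)-2-(hydroxymethyl)-N,6,8-trimethoxy-N-methyl-1,2-dihydronaphthalene-3-carboxamide | COc1cc([C@H]2c3c(cc(OC)c(O)c3OC)C=C(C(=O)N(C)OC)[C@@H]2CO)cc(OC)c1O
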